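Wednesday's and Thursday's flasks differed in their charge of free monomer, and I had to say which ended with the longer chains.

| setting | maple | cedar | larch | Wednesday's | Thursday's |
|---|---|---|---|---|---|
| free monomer | 0.43 M | 0.70 M | 1.1 M | 1.5 M | 0.40 M |
| protic impurity | 0.075 M | 0.075 M | 0.075 M | 0.0750 M | 0.0750 M |
| initiator | 2.9 mM | 2.9 mM | 2.9 mM | 2.9 mM | 2.9 mM |
| remark | run made earlier | run made earlier | run made earlier |  |  |
| time |  |  |  | 40 h | 40 h |

| run | time / h | monomer in chains / % |
|---|---|---|
| maple | 4.00 | 70.9 |
| maple | 8.00 | 79.0 |
| maple | 12.0 | 81.4 |
| maple | 15.0 | 81.1 |
| maple | 20.0 | 82.5 |
| cedar | 1.50 | 49.8 |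
| cedar | 3.00 | 69.1 |
| cedar | 6.00 | 82.7 |
| cedar | 10.0 | 86.6 |
| cedar | 20.0 | 88.7 |
| larch | 2.00 | 59.8 |
| larch | 5.00 | 82.7 |
| larch | 10.0 | 91.1 |
| larch | 15.0 | 92.8 |
| larch | 20.0 | 92.9 |

(standard deviation of a reading: 0.5 percentage points)

- the average divides the monomer in chains by the number of chains, living and dead together; two radicals that join make one chain
- the earlier runs do not show the number of chains; that part of a forecast is a guess

- which of the two ends with the longer chains by the average number of monomer units in a chain (living and dead chains, two that joined counted as one) ("neither" if they lie within 10%) (Wednesday's / Thursday's / neither)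
- average number of monomer units in a chain (living and dead chains, two that joined counted as one) at the end, Wednesday's
- average number of monomer units in a chain (living and dead chains, two that joined counted as one) at the end, Thursday's

Maple, the run with the leanest charge, read 0.0752 M of its charge outside the chains at its last reading; this was my shortfall, the charge minus the monomer in chains read last. Cedar and larch read 0.0791 M and 0.0781 M, so the readings showed no clear growth of the shortfall with the charge, and it lay close to the protic impurity charged, 0.0750 M. I read it as one free monomer lost per protic impurity, a correction to subtract from the charge. Both flasks ran 40 h, longer than the 20.0 h of the last readings, where the rise had nearly stopped, so I expected 1.42 M in chains in Wednesday's and 0.325 M in Thursday's. The chain count was my guess: if an initiator gave two radicals and two that joined made one chain, there was one chain per initiator charged, which gave 491 for Wednesday's and 112 for Thursday's.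

The forecast named Wednesday's, with 100 against 23, below my figures, and said: "Chain count is the guess".

The flasks gave 490 for Wednesday's and 112 for Thursday's, so Wednesday's ended with the longer chains.

    initiator → 2 initiating radical (k = 5.50 × 10⁻⁵ /s)
    free monomer + initiating radical → growing radical + monomer in chains (k = 37700 /M/s)
    free monomer + growing radical → monomer in chains + growing radical, rate k3*[growing radical]*[free monomer] (k = 1970 /M/s)
    2 growing radical → dead chain (k = 2.50 × 10⁷ /M/s)
    protic impurity + free monomer → quenched substrate (k = 0.00390 /M/s)

In Wednesday's, the quenching of free monomer reached the midpoint of its turnover at 2.03 min, while the reaction of free monomer to monomer in chains took 1.29 h to reach its own. The protic impurity, limiting reagent of that quench, stood at 0% of its charge at the end of Wednesday's, and subtracting my shortfall left 95.0% of Wednesday's charge for chains, against 94.7% found with 0.321% still free. For the neighbour of Wednesday's with 0.030 M of protic impurity, the shortfall scaled to that charge leaves 98.0% in chains and, at one chain per initiator charged, 507 units per chain, and that flask gave 97.7% and 505.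

The earlier runs and the new flask were generated by integration with made-up constants; the scatter is artificial.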